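**Plan**
- Cuts (chroman numbering O1–C8a, prenyl C1'–C3'): (a) the C6–C(=O) bond of the chalcone; (b) C2'=C3' of the prenyl group; (c) C3–C4 of the dihydropyran ring, after C4 is raised to a ketone and C2' to an ester carbonyl; (d) the enoate Cα=Cβ bond and the aryl O1–C2 ether.
- Enabling feature: C4 sits on arene carbon C4a, C3 carries the C1'–C2' arm, and O1–C2(CH3)2 ties C3 back to C8a. With C4=O and C2'=O this is a 1,4-dicarbonyl inside a benzopyran. It unfolds to an ortho-formyl aryl ether whose acyl anion can reach a tethered enoate.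
- Forward order: the trioxygenated A ring is bought and its three oxygens are differentiated, then the O1–C2 tether and the enoate are attached. The dihydropyran ring, the only ring made, closes next. C4 is then deoxygenated, the ester arm is grown into prenyl, and the B-ring cinnamoyl unit is joined last at C6.
- Stereochemistry: the single centre C3 comes from the chiral triazolylidene in the ring closure. It is 3S in the ketone and 3R in the target because only the CIP ranking changes. The E-enone comes from a Horner–Wadsworth–Emmons reaction.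

Key step: step 6

Assumption: both antipodes of the aminoindanol-derived N-pentafluorophenyl triazolium salt are commercial. The one used is the antipode that, by analogy with the simpler salicylaldehyde-derived enoates, opens the Si face of the enoate β-carbon.

**Step 1**
Reactants: 1 2,4,6-trihydroxybenzaldehyde
Product: 2 2,6-dihydroxy-4-methoxybenzaldehyde
Conditions: MeI (1.0 equiv), K2CO3 (1.0 equiv), acetone, 0 °C → rt
Reagents that add atoms: iodomethane, CI
Why: Williamson O-methylation under reagent control, in which the 4-OH is the most acidic hydroxyl and the only one not hydrogen-bonded to the formyl oxygen, so one equivalent each of base and MeI should alkylate it ahead of the two ortho hydroxyls.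

**Step 2**
Reactants: 2 2,6-dihydroxy-4-methoxybenzaldehyde
Product: 3 2-hydroxy-4-methoxy-6-(methoxymethoxy)benzaldehyde
Conditions: MOMCl (1.05 equiv), i-Pr2NEt, CH2Cl2, 0 °C
Reagents that add atoms: chloromethyl methyl ether, COCCl
Why: MOM protection (O-alkylation with an α-chloro ether), in which the two ortho hydroxyls are equivalent and, once one is capped, the other sits in a tight chelate with the aldehyde and reacts far more slowly, so one equivalent should stop at the mono-ether.

**Step 3**
Reactants: 3 2-hydroxy-4-methoxy-6-(methoxymethoxy)benzaldehyde; 4 3-chloro-3-methylbut-1-yne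
Product: 5 4-methoxy-2-(methoxymethoxy)-6-[(2-methylbut-3-yn-2-yl)oxy]benzaldehyde
Conditions: DBU (1.3 equiv), CuCl2·2H2O (1 mol %), MeCN, 0 °C → rt
Reagents that add atoms: none
Why: Copper-catalysed propargylic etherification of a phenol with a tertiary propargylic chloride, in which the copper acetylide ionises to an allenylidene-type electrophile that the acidic phenoxide captures at the tertiary carbon, well below the onset of the propargyl Claisen rearrangement.

**Step 4**
Reactants: 5 4-methoxy-2-(methoxymethoxy)-6-[(2-methylbut-3-yn-2-yl)oxy]benzaldehyde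
Product: 6 4-methoxy-2-(methoxymethoxy)-6-[(2-methylbut-3-en-2-yl)oxy]benzaldehyde
Conditions: H2 (1 atm), Lindlar catalyst, quinoline, EtOAc, rt
Reagents that add atoms: none
Why: Lindlar semihydrogenation, in which the poisoned palladium surface should stop at the terminal alkene and leave the aryl aldehyde, the MOM acetal and the tertiary ether untouched.

**Step 5**
Reactants: 6 4-methoxy-2-(methoxymethoxy)-6-[(2-methylbut-3-en-2-yl)oxy]benzaldehyde; 7 ethyl acrylate
Product: 8 ethyl (E)-4-[2-formyl-5-methoxy-3-(methoxymethoxy)phenoxy]-4-methylpent-2-enoate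
Conditions: Hoveyda–Grubbs II (5 mol %), 7 (5 equiv), CH2Cl2, 40 °C
Reagents that add atoms: none
Why: Olefin cross-metathesis, in which the vinyl group next to a fully substituted carbon does not homodimerise and should pair with excess acrylate to give the thermodynamically preferred E-enoate, at a temperature too low for the aromatic Claisen shift of the 1,1-dimethylallyl ether.

**Step 6**
Reactants: 8 ethyl (E)-4-[2-formyl-5-methoxy-3-(methoxymethoxy)phenoxy]-4-methylpent-2-enoate
Product: 9 ethyl 2-[(3S)-7-methoxy-5-(methoxymethoxy)-2,2-dimethyl-4-oxochroman-3-yl]acetate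
Conditions: aminoindanol-derived N-C6F5 triazolium tetrafluoroborate (20 mol %), KHMDS (18 mol %), toluene, 23 °C
Reagents that add atoms: none
Why: The carbene freed from the triazolium salt adds to the formyl group and a proton shift gives the Breslow enaminol, an acyl anion equivalent at the future C4, which attacks the β-carbon of the tethered enoate before protonation of the ester enolate and loss of the carbene deliver the 1,4-keto ester. This is the enantioselective intramolecular Stetter reaction of O-tethered salicylaldehyde enoates to 3-substituted chroman-4-ones. The dihydropyranone ring closes in the 6-exo-trig mode through the new C4–C3 bond. C3 is the only new stereocentre, and the indane wall of the catalyst together with the fixed E geometry of the enoate should leave only the Si face of the β-carbon open, which gives 3S, the arrangement that is called 3R in the target. The electron-poor C6F5 group makes the azolium acidic enough for a substoichiometric base and should speed turnover with the electron-rich, doubly ortho-substituted aldehyde, while the geminal methyl groups at C2 compress the tether and offset the crowding at the neopentylic β-carbon. The step needs Stetter addition to win over benzoin coupling and the base-labile C3–H to survive, and the intramolecular acceptor, the hindered aldehyde and a base charge kept below the catalyst loading should secure both.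

**Step 7**
Reactants: 9 ethyl 2-[(3S)-7-methoxy-5-(methoxymethoxy)-2,2-dimethyl-4-oxochroman-3-yl]acetate
Product: 10 (3R)-3-(2-hydroxyethyl)-7-methoxy-5-(methoxymethoxy)-2,2-dimethylchroman-4-ol (C4 epimers)
Conditions: LiAlH4 (excess), THF, −20 → 0 °C (9 added to the hydride); H2O/NaOH work-up
Reagents that add atoms: none
Why: Hydride reduction with LiAlH4, in which excess hydride at low temperature should reduce the ketone faster than it can enolise, so that C3 is kept, and also takes the ester to the primary alcohol, while the new C4 carbinol centre is deleted in the next step and its configuration does not matter.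

**Step 8**
Reactants: 10 (3R)-3-(2-hydroxyethyl)-7-methoxy-5-(methoxymethoxy)-2,2-dimethylchroman-4-ol
Product: 11 2-[(3S)-7-methoxy-5-(methoxymethoxy)-2,2-dimethylchroman-3-yl]ethan-1-ol
Conditions: H2 (1 atm), 10 % Pd/C, EtOH, rt
Reagents that add atoms: none
Why: Catalytic hydrogenolysis of a benzylic C–O bond, in which C4–OH is the only benzylic C–O bond and is activated by oxygens ortho (C5, C8a) and para (C7) to C4a, while the neutral medium spares the MOM acetal and avoids an E1 loss of H3 that would erase the stereocentre.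

**Step 9**
Reactants: 11 2-[(3S)-7-methoxy-5-(methoxymethoxy)-2,2-dimethylchroman-3-yl]ethan-1-ol
Product: 12 2-[(3S)-7-methoxy-5-(methoxymethoxy)-2,2-dimethylchroman-3-yl]acetaldehyde
Conditions: Dess–Martin periodinane, CH2Cl2, 0 °C → rt
Reagents that add atoms: none
Why: Dess–Martin oxidation, a mild non-basic conversion of the primary alcohol into the aldehyde in which C3 lies β to the new carbonyl and cannot epimerise.

**Step 10**
Reactants: 12 2-[(3S)-7-methoxy-5-(methoxymethoxy)-2,2-dimethylchroman-3-yl]acetaldehyde
Product: 13 (3R)-7-methoxy-5-(methoxymethoxy)-2,2-dimethyl-3-(3-methylbut-2-en-1-yl)chroman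
Conditions: i-PrPPh3I, n-BuLi, THF, 0 °C; then 12, −78 °C → rt
Reagents that add atoms: isopropyltriphenylphosphonium iodide, CC(C)[P+](c1ccccc1)(c1ccccc1)c1ccccc1.[I-]
Why: Wittig olefination with the non-stabilised isopropylidene ylide, which adds C3' and its two methyl groups and raises no question of alkene geometry because the new terminus is symmetrical.

**Step 11**
Reactants: 14 2,4-dihydroxybenzaldehyde
Product: 15 2,4-bis(methoxymethoxy)benzaldehyde
Conditions: MOMCl (3 equiv), K2CO3 (excess), acetone, reflux
Reagents that add atoms: chloromethyl methyl ether, COCCl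
Why: MOM protection of both phenols, in which excess reagent and heating should overcome the chelation of the 2-OH to the aldehyde.

**Step 12**
Reactants: 15 2,4-bis(methoxymethoxy)benzaldehyde
Product: 16 (E)-3-[2,4-bis(methoxymethoxy)phenyl]-N-methoxy-N-methylprop-2-enamide
Conditions: (EtO)2P(O)CH2C(O)N(OMe)Me, NaH, THF, 0 °C → rt
Reagents that add atoms: diethyl [2-(methoxy(methyl)amino)-2-oxoethyl]phosphonate, CCOP(=O)(CC(=O)N(C)OC)OCC
Why: Horner–Wadsworth–Emmons olefination, in which the stabilised phosphonate anion and an aryl aldehyde should give the E-alkene that becomes the chalcone double bond.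

**Step 13**
Reactants: 13 (3R)-7-methoxy-5-(methoxymethoxy)-2,2-dimethyl-3-(3-methylbut-2-en-1-yl)chroman; 16 (E)-3-[2,4-bis(methoxymethoxy)phenyl]-N-methoxy-N-methylprop-2-enamide
Product: 18 (E)-3-[2,4-bis(methoxymethoxy)phenyl]-1-[(3R)-7-methoxy-5-(methoxymethoxy)-2,2-dimethyl-3-(3-methylbut-2-en-1-yl)chroman-6-yl]prop-2-en-1-one, via C6-aryllithium 17 (not isolated)
Conditions: n-BuLi (1.2 equiv), THF, 0 °C; then 16, −78 → 0 °C; H2O
Reagents that add atoms: none
Why: Directed ortho-metalation followed by ketone synthesis from an N-methoxy-N-methylamide, in which the MOM group chelates lithium and, reinforced by the 7-OMe, should steer deprotonation to C6 (its only free ortho position) rather than C8, and the non-enolisable amide accepts a single 1,2-addition so that no tertiary alcohol forms.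

**Step 14**
Reactants: 18 (E)-3-[2,4-bis(methoxymethoxy)phenyl]-1-[(3R)-7-methoxy-5-(methoxymethoxy)-2,2-dimethyl-3-(3-methylbut-2-en-1-yl)chroman-6-yl]prop-2-en-1-one
Product: 19 (E)-3-(2,4-dihydroxyphenyl)-1-[(3R)-5-hydroxy-7-methoxy-2,2-dimethyl-3-(3-methylbut-2-en-1-yl)chroman-6-yl]prop-2-en-1-one
Conditions: HCl (0.5 M in MeOH), rt, dark
Reagents that add atoms: none
Why: Acid-catalysed acetal exchange (MOM cleavage) in methanol, a mild protocol that prenylated 2'-hydroxychalcones tolerate, run at room temperature and in the dark to hold back oxa-Michael closure to the flavanone and E→Z isomerisation, and without effect on C3.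

**Compound list**
1 | 2,4,6-trihydroxybenzaldehyde | O=Cc1c(O)cc(O)cc1O | starting material
2 | 2,6-dihydroxy-4-methoxybenzaldehyde | COc1cc(O)c(C=O)c(O)c1 | intermediate
3 | 2-hydroxy-4-methoxy-6-(methoxymethoxy)benzaldehyde | COc1cc(O)c(C=O)c(OCOC)c1 | intermediate
4 | 3-chloro-3-methylbut-1-yne | CC(C)(Cl)C#C | starting material
5 | 4-methoxy-2-(methoxymethoxy)-6-[(2-methylbut-3-yn-2-yl)oxy]benzaldehyde | COc1cc(OCOC)c(C=O)c(OC(C)(C)C#C)c1 | intermediate
6 | 4-methoxy-2-(methoxymethoxy)-6-[(2-methylbut-3-en-2-yl)oxy]benzaldehyde | COc1cc(OCOC)c(C=O)c(OC(C)(C)C=C)c1 | intermediate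
7 | ethyl acrylate | C=CC(=O)OCC | starting material
8 | ethyl (E)-4-[2-formyl-5-methoxy-3-(methoxymethoxy)phenoxy]-4-methylpent-2-enoate | COc1cc(OCOC)c(C=O)c(OC(C)(C)/C=C/C(=O)OCC)c1 | intermediate
9 | ethyl 2-[(3S)-7-methoxy-5-(methoxymethoxy)-2,2-dimethyl-4-oxochroman-3-yl]acetate | COc1cc(OCOC)c2C(=O)[C@@H](CC(=O)OCC)C(C)(C)Oc2c1 | intermediate
10 | (3R)-3-(2-hydroxyethyl)-7-methoxy-5-(methoxymethoxy)-2,2-dimethylchroman-4-ol, C4 epimers | COc1cc(OCOC)c2C(O)[C@@H](CCO)C(C)(C)Oc2c1 | intermediate
11 | 2-[(3S)-7-methoxy-5-(methoxymethoxy)-2,2-dimethylchroman-3-yl]ethan-1-ol | COc1cc(OCOC)c2C[C@@H](CCO)C(C)(C)Oc2c1 | intermediate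
12 | 2-[(3S)-7-methoxy-5-(methoxymethoxy)-2,2-dimethylchroman-3-yl]acetaldehyde | COc1cc(OCOC)c2C[C@@H](CC=O)C(C)(C)Oc2c1 | intermediate
13 | (3R)-7-methoxy-5-(methoxymethoxy)-2,2-dimethyl-3-(3-methylbut-2-en-1-yl)chroman | COc1cc(OCOC)c2C[C@@H](CC=C(C)C)C(C)(C)Oc2c1 | intermediate
14 | 2,4-dihydroxybenzaldehyde | O=Cc1ccc(O)cc1O | starting material
15 | 2,4-bis(methoxymethoxy)benzaldehyde | COCOc1ccc(C=O)c(OCOC)c1 | intermediate
16 | (E)-3-[2,4-bis(methoxymethoxy)phenyl]-N-methoxy-N-methylprop-2-enamide | COCOc1ccc(/C=C/C(=O)N(C)OC)c(OCOC)c1 | intermediate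
17 | [(3R)-7-methoxy-5-(methoxymethoxy)-2,2-dimethyl-3-(3-methylbut-2-en-1-yl)chroman-6-yl]lithium | COc1cc2c(c(OCOC)c1[Li])C[C@@H](CC=C(C)C)C(C)(C)O2 | intermediate (not isolated)
18 | (E)-3-[2,4-bis(methoxymethoxy)phenyl]-1-[(3R)-7-methoxy-5-(methoxymethoxy)-2,2-dimethyl-3-(3-methylbut-2-en-1-yl)chroman-6-yl]prop-2-en-1-one | COc1cc2c(c(OCOC)c1C(=O)/C=C/c1ccc(OCOC)cc1OCOC)C[C@@H](CC=C(C)C)C(C)(C)O2 | intermediate
19 | (E)-3-(2,4-dihydroxyphenyl)-1-[(3R)-5-hydroxy-7-methoxy-2,2-dimethyl-3-(3-methylbut-2-en-1-yl)chroman-6-yl]prop-2-en-1-one | COc1cc2c(c(O)c1C(=O)/C=C/c1ccc(O)cc1O)C[C@@H](CC=C(C)C)C(C)(C)O2 | target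

**Step count**
Total: 14 steps. Longest linear sequence: 12 steps (steps 1–10, 13 and 14). Steps 11 and 12 form the side branch.

**Steps most likely to fail**

(i) Step 6.
- Risk: the carbene may add slowly to the electron-rich, doubly ortho-substituted aldehyde, and the enaminol may attack the neopentylic β-carbon slowly. Long reaction times would then lower the facial selectivity and allow enolisation, or retro-oxa-Michael opening, at C3.
- Fallback: it sets out from 8 and returns at 10, and it separates ring closure from stereocontrol.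
- Ring closure: 8 is closed with a small achiral thiazol-2-ylidene (3-benzyl-5-(2-hydroxyethyl)-4-methylthiazolium chloride, Et3N, dioxane, 70 °C). This gives racemic ethyl 2-[7-methoxy-5-(methoxymethoxy)-2,2-dimethyl-4-oxochroman-3-yl]acetate F1.
- Stereocontrol: C3 of this ketone is labile to base, so asymmetric transfer hydrogenation under dynamic kinetic resolution is applied (RuCl[(S,S)-TsDPEN](p-cymene), HCO2H–Et3N, 40 °C). By analogy with 4-chromanone it should deliver the 4S carbinol with a cis relationship, funnelling both enantiomers into ethyl 2-[(3R,4S)-4-hydroxy-7-methoxy-5-(methoxymethoxy)-2,2-dimethylchroman-3-yl]acetate F2.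
- Return: this hydroxy ester should lactonise to (3aR,9bS)-7-methoxy-9-(methoxymethoxy)-4,4-dimethyl-3,3a,4,9b-tetrahydro-2H-furo[3,2-c]chromen-2-one F3. LiAlH4 opens the lactone to 10 as a single C4 epimer.

(ii) Step 5.
- Risk: metathesis at the vinyl group next to the quaternary carbon may be sluggish. Catalyst decay, acrylate self-coupling and, on prolonged heating, a [3,3] shift or ionisation of the tertiary allyl aryl ether could then take over.
- Fallback: it sets out from 6 and returns at 8, and it replaces metathesis by cleavage and olefination.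
- Cleavage: Lemieux–Johnson oxidation (OsO4 cat., NaIO4, 2,6-lutidine, dioxane–H2O) gives 2-[2-formyl-5-methoxy-3-(methoxymethoxy)phenoxy]-2-methylpropanal F4.
- Olefination: one equivalent of Ph3P=CHCO2Et (CH2Cl2, rt) should react only at the α-aryloxy aliphatic aldehyde. The aryl aldehyde is deactivated by three donor oxygens and is flanked on both sides. The stabilised ylide gives the E-enoate 8.

(iii) Step 13.
- Risk: deprotonation at C8 may compete, lithiation may be incomplete, or the crowded aryllithium may be captured slowly or in conjugate fashion.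
- Fallback: it sets out from 13, uses 15, and returns at 19. Regiocontrol passes from lithium chelation to a free phenol.
- Phenol: brief treatment with HCl in MeOH gives (3R)-7-methoxy-2,2-dimethyl-3-(3-methylbut-2-en-1-yl)chroman-5-ol F5.
- Formylation: magnesium-mediated ortho-formylation (Casnati–Skattebøl; MgCl2, Et3N, paraformaldehyde, MeCN, reflux) can only reach C6. It gives (3R)-5-hydroxy-7-methoxy-2,2-dimethyl-3-(3-methylbut-2-en-1-yl)chroman-6-carbaldehyde F6.
- Methyl ketone: MeMgBr (2.5 equiv, THF, 0 °C) gives (3R)-6-(1-hydroxyethyl)-7-methoxy-2,2-dimethyl-3-(3-methylbut-2-en-1-yl)chroman-5-ol F7. MnO2 oxidises it to 1-[(3R)-5-hydroxy-7-methoxy-2,2-dimethyl-3-(3-methylbut-2-en-1-yl)chroman-6-yl]ethan-1-one F8.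
- Chalcone: Claisen–Schmidt condensation with 15 (KOH, EtOH, rt) gives (E)-3-[2,4-bis(methoxymethoxy)phenyl]-1-[(3R)-5-hydroxy-7-methoxy-2,2-dimethyl-3-(3-methylbut-2-en-1-yl)chroman-6-yl]prop-2-en-1-one F9. The conditions of step 14 then convert it into 19.

**Further compounds**
F1 | step 6 | racemic ethyl 2-[7-methoxy-5-(methoxymethoxy)-2,2-dimethyl-4-oxochroman-3-yl]acetate | COc1cc(OCOC)c2C(=O)C(CC(=O)OCC)C(C)(C)Oc2c1
F2 | step 6 | ethyl 2-[(3R,4S)-4-hydroxy-7-methoxy-5-(methoxymethoxy)-2,2-dimethylchroman-3-yl]acetate | COc1cc(OCOC)c2[C@@H](O)[C@@H](CC(=O)OCC)C(C)(C)Oc2c1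
F3 | step 6 | (3aR,9bS)-7-methoxy-9-(methoxymethoxy)-4,4-dimethyl-3,3a,4,9b-tetrahydro-2H-furo[3,2-c]chromen-2-one | COc1cc(OCOC)c2[C@H]3OC(=O)C[C@H]3C(C)(C)Oc2c1
F4 | step 5 | 2-[2-formyl-5-methoxy-3-(methoxymethoxy)phenoxy]-2-methylpropanal | COc1cc(OCOC)c(C=O)c(OC(C)(C)C=O)c1
F5 | step 13 | (3R)-7-methoxy-2,2-dimethyl-3-(3-methylbut-2-en-1-yl)chroman-5-ol | COc1cc(O)c2C[C@@H](CC=C(C)C)C(C)(C)Oc2c1
F6 | step 13 | (3R)-5-hydroxy-7-methoxy-2,2-dimethyl-3-(3-methylbut-2-en-1-yl)chroman-6-carbaldehyde | COc1cc2c(c(O)c1C=O)C[C@@H](CC=C(C)C)C(C)(C)O2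
F7 | step 13 | (3R)-6-(1-hydroxyethyl)-7-methoxy-2,2-dimethyl-3-(3-methylbut-2-en-1-yl)chroman-5-ol, carbinol epimers | COc1cc2c(c(O)c1C(C)O)C[C@@H](CC=C(C)C)C(C)(C)O2
F8 | step 13 | 1-[(3R)-5-hydroxy-7-methoxy-2,2-dimethyl-3-(3-methylbut-2-en-1-yl)chroman-6-yl]ethan-1-one | COc1cc2c(c(O)c1C(C)=O)C[C@@H](CC=C(C)C)C(C)(C)O2
F9 | step 13 | (E)-3-[2,4-bis(methoxymethoxy)phenyl]-1-[(3R)-5-hydroxy-7-methoxy-2,2-dimethyl-3-(3-methylbut-2-en-1-yl)chroman-6-yl]prop-2-en-1-one | COc1cc2c(c(O)c1C(=O)/C=C/c1ccc(OCOC)cc1OCOC)C[C@@H](CC=C(C)C)C(C)(C)O2
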